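(The readings are calculated for an exercise.)

**The leftover.** I started from what the coupling partner had to leave over in the flask. Taking one coupling partner per substrate reacted, I reckoned its equivalents, the charge of coupling partner over both substrates together, 1.50. That left a reserve of 33.3 % of its own charge.

| flask | left-handed substrate | right-handed substrate | coupling partner | racemization catalyst | remark | time |
|---|---|---|---|---|---|---|
| spring | 20 mM | 20 mM | 60 mM | 7.4 µM | run made earlier |  |
| winter | 20 mM | 20 mM | 60 mM | 16 µM | run made earlier |  |
| autumn | 10 mM | 10 mM | 60 mM | 11 µM | run made earlier |  |
| flask | 20 mM | 20 mM | 60.0 mM | 11 µM |  | 1.0 h |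

| run | time / min | left-handed substrate / % | right-handed substrate / % |
|---|---|---|---|
| spring | 4.00 | 22 | 32 |
| spring | 8.00 | 10 | 23 |
| spring | 20.0 | 0 | 7 |
| spring | 50.0 | 1 | 0 |
| winter | 12.0 | 7 | 21 |
| winter | 25.0 | 5 | 6 |
| winter | 40.0 | 0 | 4 |
| winter | 50.0 | 2 | 0 |
| autumn | 12.0 | 4 | 18 |
| autumn | 25.0 | 0 | 5 |
| autumn | 40.0 | 1 | 0 |
| autumn | 50.0 | 3 | 2 |

(readings scatter by 2 percentage points)

1. part of the left-handed substrate and right-handed substrate charged together that has reacted at 1.0 h
2. excess of left-handed product over right-handed product in the product at 1.0 h
3. excess of right-handed substrate over left-handed substrate among what is left of the two at 1.0 h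

- coupling partner is single-handed; left-handed substrate and right-handed substrate are mirror images of each other, charged as a racemate, each of them at the stated concentration
- an excess is below zero if the other one leads
- the handed part of coupling partner does not stay in what it makes, so the products of the two hands are mirror images too

**Two extremes.** In the spring run the right-handed substrate, the slower hand, read 32 % at 4.00 min. From its starting half of the charge, that reads as a rate of 0.112 /min. I took this rate as proportional to the coupling partner and set racemization aside. With the coupling partner held at its charge, a pseudo-first-order decay, the flask would keep 0.0619 % of right-handed substrate at 1.0 h. With the coupling partner standing at its reserve throughout, the flask would keep 5.37 %. The coupling partner in the flask falls from its full charge towards that reserve, so I expected the right-handed substrate to lie between these two.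

**The forecast.** The forecast saw the decay “no clear slowing as the partner is used”, whereas I let the rate fall. It gave 99.7 % reacted, 9 % for the product excess and 70 % for the substrate excess.

**The flask.** The flask gave 98.7 %, −0.360 % and 69.9 %. The forecast stood within tolerance on the first and third and parted on the product excess.

    coupling partner + right-handed substrate → right-handed product (k = 0.0360 /M/s)
    left-handed substrate + racemization catalyst ⇌ right-handed substrate + racemization catalyst, rate k2*[racemization catalyst]*[left-handed substrate] forward; the back reaction follows from the equilibrium constant (k = 25.0 /M/s)
    2 racemization catalyst ⇌ resting dimer (K = 52000 /M, k = 66.0 /M/s)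
    left-handed product ⇌ right-handed product (k = 2.90 × 10⁻⁴ /s)
    coupling partner + left-handed substrate → left-handed product (k = 0.0800 /M/s)

**The neighbour.** The flask ended with 34 % of its coupling partner against the reckoned 33.3 %, and with 1.12 % of right-handed substrate, inside my bracket. A neighbour charged with 15 mM of coupling partner has equivalents of 0.375, below one. On that count the coupling partner is the limiting reagent, and its charge allows a reacted share of 37.5 %. The neighbour reached 37.3 % at 1.0 h, with 0.407 % of its coupling partner left.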